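## Analysis of the target

Target 12 is a 2,3-dihydrobenzofuran-6(5H)-one. A dihydrofuran ring B (O1, C2, C3, C3a, C7a) is fused along C3a–C7a to a six-membered ring A (C3a, C4, C5, C6, C7, C7a). Ring A is not aromatic but a linearly conjugated dienone, C6(=O)–C7=C7a–C3a=C4, closed by the sp3 carbon C5. The C6 carbonyl is a vinylogous ester of O1, which makes it the less electrophilic end of the dioxygenated C5/C6 edge. There are three stereocentres: C2 (S, 3,4,5-trimethoxyphenyl) and C3 (S, methyl) are trans on ring B, and C5 (S) is quaternary with allyl and methoxy, the allyl group lying on the face of the C3 methyl. C5 is separated from C3 by the flat C3a=C4 unit, so the ring-B centres cannot be expected to steer it. Sensitive points are the dienone (acid-induced allyl migration with aromatisation, [3,3] shifts of the 1,5-diene C3a=C4–C5–CH2–CH=CH2), the benzylic aryl ether bond C2–O1 and the terminal alkene. The difficulty is to deliver ring A at the quinol oxidation level, with a remote quaternary centre of defined configuration, without falling back to an arene. The plan rests on C3: a methyl-bearing methine that joins C2 to ring carbon C3a is the α-carbon of propanal after arylation by a quinone. The two quinone oxygens reappear as O1 on C7a and as the oxygen on C5, and a methoxy substituent of the quinone stands in for the C6 oxygen.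

## Retrosynthetic reasoning

**12 to 11.** The O–CH3 bond at C5 is cut last. It changes no stereocentre, and the tertiary alcohol 11 is the direct product of a carbonyl addition. The forward step must alkylate a hindered tertiary α-ketol without forming a free alkoxide, because that alkoxide is a 3-oxido-1,5-diene.

**11 to 9.** The C5–allyl bond is cut, which turns the C5/C6 edge into the o-quinone 9. The cut is made here because O1 tells the two carbonyls apart: C6=O is damped as a vinylogous ester, C5=O is not. The forward reaction must transfer allyl 1,2 to C5 only, on the Re face (the face of the C3 methyl), under reagent control and without base or reductant.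

**9 to 8.** The o-quinone is traced to the phenol 8, with C5–OH and C6–OMe on an aromatic ring A. The C6 methoxy group is the stored form of the C6 carbonyl, and the neighbouring free phenol is what lets an oxidant single it out from the three methoxy groups on the other ring. The forward step must oxidise ortho (at C6) and not para (at C7a), where attack would open ring B.

**8 to 7.** The O1–C2 bond is cut. C2 is benzylic to the trimethoxyphenyl ring, so the forward closure can run through a cation captured by the ortho phenol. Both carbinol epimers of 7 then converge on the trans ring, and C2 need not be controlled when the C2–aryl bond is made.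

**7 to 4 and 6.** The C2–aryl bond is cut to an aryl Grignard reagent 6 (from bromide 5) and lactol 4, the ring-closed form of an α-aryl aldehyde. The lactol brings C3 in the right configuration and both ring-A oxygens in place.

**4 to 1 and 2.** C3–C3a and O1–C2 are cut together. Propanal 1 supplies C2, C3 and the methyl group, and quinone 2 supplies ring A complete. The forward reaction must arylate the α-carbon of 1 at one quinone CH out of three and on one enantioface. The methoxy group of 2 chooses the carbon, and a chiral secondary amine chooses the face.

## Alternatives that were turned down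

**Alternative 1: ring A by enolate acylation of a lactone.**
- Disconnection: C7=C7a is cut. Ring B is kept as a γ-butyrolactone whose carbonyl carbon is C7a, and C4–C7 hang on C3a as a chain ending in a methyl ketone (lactone ketone A2).
- Forward key step: LiN(SiMe3)2 deprotonates the C7 methyl group of A2, the enolate attacks the lactone carbonyl, and acid dehydrates the hemiketal to the vinylogous ester A1. Loss of the C4 silyloxy group with C3a–H would then give 12.
- For: no o-quinone appears. C5 is set in an open-chain fragment, where absolute control of a tertiary ether is established practice; on this point it is stronger than the chosen route.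
- Against: A2 carries five stereocentres (C2, C3, C3a, C4, C5), two of which are destroyed afterwards, and would need well over ten steps. The lactone α-proton C3a–H competes with the methyl ketone protons, and its enolate can expel the C4 silyloxy group before ring A closes.
- Comparison: the chosen route buys ring A complete with the quinone and reaches the same skeleton in about half the steps. It pays with an unproven facial control at C5.

**Alternative 2: rhodium carbenoid insertion into the benzylic C–H bond.**
- Disconnection: C2–C3 is cut. The precursor is the aryldiazoacetate A3, with the trimethoxybenzyl group as an ether on the future O1.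
- Forward key step: Rh2(R-PTTL)4 (dirhodium tetrakis[N-phthaloyl-(R)-tert-leucinate], divalent rhodium) forms the carbenoid at C3, which inserts into the benzylic C–H bond and closes ring B as the cis ester A4.
- For: C2 and C3 are set together in one catalyst-controlled event of a well-established type. It needs neither a configurationally labile α-aryl aldehyde nor a cation closure; here it is stronger.
- Against: A4 is cis and must be epimerised at C3. The ester must be taken down to a methyl group in about three steps. Ring A carries only the C6 oxygen, so C5 must be oxygenated later, with a choice between C5 and C7 that nothing in the substrate decides. The same allylation and methylation remain.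
- Comparison: it is roughly twice as long and ends in the same open end-game. The chosen route has the methyl group and both ring-A oxygens in place from the first step.

**Alternative 3: anodic catechol oxidation with ring closure by the side-chain hydroxyl.**
- Disconnection: O1–C7a is cut. The precursor is the catechol carbinol A5.
- Forward key step: anodic oxidation at carbon (LiClO4, acetonitrile with hexafluoroisopropanol) gives the o-quinone of A5, the C2 hydroxyl adds to C7a, and the cyclised catechol is oxidised again to A6, which has the structure of o-quinone 9.
- For: no chemical oxidant and no demethylation are needed, so the ortho/para question of the chosen oxidation step does not arise; on this point it is stronger.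
- Against: closure through oxygen retains the carbinol configuration, so A5 must be a single (1S,2S) isomer and the stereoconvergence of a cation closure is lost. A5 needs the same α-arylpropanal chemistry plus a diastereoselective aryl addition. The open-chain 4-alkyl-o-quinone lacks the vinylogous ester stabilisation until ring B has closed and can tautomerise at C3.
- Comparison: it joins the chosen route at 9 and shares the end-game, but needs more steps to get there. The chosen route reaches 9 in four linear steps.

Key step: step 1

Remark 1: the sense of induction in step 1 is assigned from the steric shielding model of diarylprolinol silyl ethers. The (R)-catalyst leaves the Re face of the (E)-enamine open, which gives (S) at the α-carbon because the formyl carbon outranks the aryl carbon.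

Remark 2: no model fixes in advance which antipode of the diol catalyst in step 6 serves the Re face of an o-quinone carbonyl. It is settled by one pair of trial runs, the two C5 epimers being diastereomers.

## Route

Step 1
Reactants: 1 propanal; 2 2-methoxy-1,4-benzoquinone
Product: 4 (3S)-6-methoxy-3-methyl-2,3-dihydrobenzofuran-2,5-diol as its two C2 lactol epimers, via hydroquinone aldehyde 3 (not isolated)
Conditions: 1 (2 equiv), (R)-2-[diphenyl(trimethylsilyloxy)methyl]pyrrolidine (10 mol %), EtOH/H2O, −20 °C, Ar
Reagents that add atoms: none
Why: Propanal condenses with the (R)-prolinol silyl ether to the (E)-enamine, whose β-carbon adds in Michael fashion to quinone carbon C5 of 2 (the CH para to the methoxy-bearing carbon and β to the C1 carbonyl, which the methoxy group does not damp), forming C3–C3a. Enolisation aromatises the adduct to the hydroquinone, and hydrolysis of the iminium ion releases aldehyde 3 and the catalyst. The phenol that was the C4 carbonyl oxygen of the quinone, now ortho to the side chain, adds to the aldehyde (5-exo-trig) and closes ring B as lactol 4, forming O1–C2. The closest known reaction type is the diarylprolinol silyl ether-catalysed enantioselective α-arylation of aldehydes with quinones, which gives 3-alkyl-2,3-dihydrobenzofuran-2-ols. C3 is set by the catalyst: the diphenyl(silyloxy)methyl group of the (R)-pyrrolidine blocks the Si face of the s-trans (E)-enamine, the quinone arrives on the Re face and the α-carbon becomes (S). Regioselectivity among the three quinone CH positions is needed and is secured by the methoxy group, which deactivates the C4 carbonyl and carbon C3 by donation; the hindered catalyst nitrogen secures chemoselectivity over amine addition to the quinone. Lactol formation withdraws the free α-aryl aldehyde and so shields the new centre from enolisation; the anomeric carbon is left as a mixture because step 4 erases it.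

Step 2
Reactants: 5 5-bromo-1,2,3-trimethoxybenzene
Product: 6 (3,4,5-trimethoxyphenyl)magnesium bromide as a titrated THF solution
Conditions: Mg turnings, I2 (cat.), THF, reflux
Reagents that add atoms: magnesium, [Mg]
Why: Grignard formation by insertion of magnesium into the aryl C–Br bond; the methoxy groups are inert.

Step 3
Reactants: 4 (3S)-6-methoxy-3-methyl-2,3-dihydrobenzofuran-2,5-diol; 6 (3,4,5-trimethoxyphenyl)magnesium bromide
Product: 7 2-[(2S)-1-hydroxy-1-(3,4,5-trimethoxyphenyl)propan-2-yl]-5-methoxybenzene-1,4-diol as a mixture of carbinol epimers
Conditions: 6 (3.5 equiv), THF, −40 → 0 °C, Ar; degassed sat. aq. NH4Cl; crude used at once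
Reagents that add atoms: none
Why: Grignard addition to a lactol: two equivalents deprotonate the C5 phenol and the lactol hydroxyl, the magnesium lactolate opens to the phenoxide aldehyde, and a third equivalent adds to the carbonyl, forming the C2–aryl bond. Aryl Grignard addition to an aldehyde is much faster than α-deprotonation, and any enolate that forms does not go on to product, so C3 should pass unchanged. The carbinol configuration does not matter because step 4 erases it.

Step 4
Reactants: 7 2-[(2S)-1-hydroxy-1-(3,4,5-trimethoxyphenyl)propan-2-yl]-5-methoxybenzene-1,4-diol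
Product: 8 (2S,3S)-6-methoxy-3-methyl-2-(3,4,5-trimethoxyphenyl)-2,3-dihydrobenzofuran-5-ol
Conditions: TsOH·H2O (10 mol %), degassed CH2Cl2 (0.02 M), 0 °C → rt
Reagents that add atoms: none
Why: Acid-catalysed cyclodehydration (SN1): the carbinol ionises to the benzylic cation stabilised by the trimethoxyphenyl ring, and the ortho phenol oxygen captures it in a five-membered closure, forming O1–C2; only this phenol can reach C2. Both carbinol epimers converge, and the aryl group takes the face away from the C3 methyl, so C2 becomes (S), trans, under control of C3.

Step 5
Reactants: 8 (2S,3S)-6-methoxy-3-methyl-2-(3,4,5-trimethoxyphenyl)-2,3-dihydrobenzofuran-5-ol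
Product: 9 (2S,3S)-3-methyl-2-(3,4,5-trimethoxyphenyl)-2,3-dihydrobenzofuran-5,6-dione
Conditions: IBX (1.2 equiv), DMF, 0 °C → rt, dark; pH 7 buffer/EtOAc work-up below 25 °C; used crude
Reagents that add atoms: 2-iodoxybenzoic acid (IBX), O=C1OI(=O)(O)c2ccccc12
Why: Oxidative demethylation of a 2-methoxyphenol by pentavalent iodine: the C5 phenol binds to iodine, an iodyl oxygen passes to the ortho carbon C6, whose methoxy group stabilises the developing charge, and the mixed ketal loses methanol to give the o-quinone. Delivery within the iodine ester keeps the oxidant from the para carbon C7a, where attack would open ring B. The trimethoxyphenyl ring has no free hydroxyl and is left alone.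

Step 6
Reactants: 9 (2S,3S)-3-methyl-2-(3,4,5-trimethoxyphenyl)-2,3-dihydrobenzofuran-5,6-dione
Product: 11 (2S,3S,5S)-5-allyl-5-hydroxy-3-methyl-2-(3,4,5-trimethoxyphenyl)-2,3-dihydrobenzofuran-6(5H)-one, via borate ester 10 (not isolated)
Conditions: allylB(OiPr)2 (1.5 equiv), 3,3′-Br2-BINOL (15 mol %, the antipode that adds to the Re face of C5=O), PhCF3/toluene, −35 °C; H2O
Reagents that add atoms: allyldiisopropoxyborane, C=CCB(OC(C)C)OC(C)C
Why: Proposed new method: the chiral diol exchanges one isopropoxy group on boron, the more Lewis-acidic mixed boronate binds the C5 carbonyl (C6=O is damped as a vinylogous ester of O1) and passes the allyl group through a closed six-membered chair transition state, so addition is 1,2 and at C5, and the binaphthyl chooses the face, of which the Re face (the face of the C3 methyl) gives (5S). The closest known reaction type is the chiral-biphenol-catalysed enantioselective allylboration of ketones, with the enantioselective allylation of isatins as the nearest flat 1,2-dicarbonyl case; an o-quinone has not been shown as acceptor. The reagent is neither basic nor reducing, which the o-quinone requires.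

Step 7
Reactants: 11 (2S,3S,5S)-5-allyl-5-hydroxy-3-methyl-2-(3,4,5-trimethoxyphenyl)-2,3-dihydrobenzofuran-6(5H)-one
Product: 12 (2S,3S,5S)-5-allyl-5-methoxy-3-methyl-2-(3,4,5-trimethoxyphenyl)-2,3-dihydrobenzofuran-6(5H)-one
Conditions: MeI (10 equiv), Ag2O (3 equiv), 4 Å MS, MeCN, rt, dark
Reagents that add atoms: iodomethane, CI
Why: Purdie methylation: Ag2O-assisted SN2 alkylation of the tertiary α-ketol hydroxyl, which touches no stereocentre. No free alkoxide forms, so the anionic oxy-Cope shift of the 3-oxido-1,5-diene and base-induced ketol shifts are avoided, and the soft electrophile should leave the vinylogous ester carbonyl alone.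

## Compound list

1 | propanal | CCC=O | starting material
2 | 2-methoxy-1,4-benzoquinone | COC1=CC(=O)C=CC1=O | starting material
3 | (2S)-2-(2,5-dihydroxy-4-methoxyphenyl)propanal | C[C@H](C=O)c1cc(O)c(OC)cc1O | intermediate
4 | (3S)-6-methoxy-3-methyl-2,3-dihydrobenzofuran-2,5-diol (C2 lactol epimers) | C[C@@H]1C(O)Oc2cc(OC)c(O)cc12 | intermediate
5 | 5-bromo-1,2,3-trimethoxybenzene | COc1cc(Br)cc(OC)c1OC | starting material
6 | (3,4,5-trimethoxyphenyl)magnesium bromide | COc1cc([Mg]Br)cc(OC)c1OC | intermediate
7 | 2-[(2S)-1-hydroxy-1-(3,4,5-trimethoxyphenyl)propan-2-yl]-5-methoxybenzene-1,4-diol (carbinol epimers) | C[C@H](C(O)c1cc(OC)c(OC)c(OC)c1)c1cc(O)c(OC)cc1O | intermediate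
8 | (2S,3S)-6-methoxy-3-methyl-2-(3,4,5-trimethoxyphenyl)-2,3-dihydrobenzofuran-5-ol | C[C@@H]1[C@@H](c2cc(OC)c(OC)c(OC)c2)Oc2cc(OC)c(O)cc12 | intermediate
9 | (2S,3S)-3-methyl-2-(3,4,5-trimethoxyphenyl)-2,3-dihydrobenzofuran-5,6-dione | C[C@@H]1[C@@H](c2cc(OC)c(OC)c(OC)c2)OC2=CC(=O)C(=O)C=C12 | intermediate
10 | diisopropyl (2S,3S,5S)-5-allyl-3-methyl-6-oxo-2-(3,4,5-trimethoxyphenyl)-2,3,5,6-tetrahydrobenzofuran-5-yl borate | C=CC[C@]1(OB(OC(C)C)OC(C)C)C=C2C(=CC1=O)O[C@H](c1cc(OC)c(OC)c(OC)c1)[C@H]2C | intermediate
11 | (2S,3S,5S)-5-allyl-5-hydroxy-3-methyl-2-(3,4,5-trimethoxyphenyl)-2,3-dihydrobenzofuran-6(5H)-one | C=CC[C@]1(O)C=C2C(=CC1=O)O[C@H](c1cc(OC)c(OC)c(OC)c1)[C@H]2C | intermediate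
12 | (2S,3S,5S)-5-allyl-5-methoxy-3-methyl-2-(3,4,5-trimethoxyphenyl)-2,3-dihydrobenzofuran-6(5H)-one | C=CC[C@]1(OC)C=C2C(=CC1=O)O[C@H](c1cc(OC)c(OC)c(OC)c1)[C@H]2C | target

## Step count and least certain steps

Total steps: 7. Longest linear sequence: 6 (steps 1, 3, 4, 5, 6, 7).

**Step 6 (proposed new method).**
- Risk: poor or wrong-sense facial selectivity, because the two ring atoms flanking C5=O (C4 and C6) differ little in size on a flat quinone. An uncatalysed background addition to the activated 1,2-dione can outrun the catalyst. Quinone 9 can tautomerise at C3 (γ to C5=O) to its p-quinone methide and aromatise to the benzofuran if it is kept long or meets base.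
- Fallback: it sets out from 9 and comes back at 11. Quinone 9 is treated with preformed triallyldiindium tribromide, (C3H5)3In2Br3 (from indium powder and allyl bromide), in DMF at 0 °C, a known 1,2-allylation of quinones. This should give 11 together with its C5 epimer, (2S,3S,5R)-5-allyl-5-hydroxy-3-methyl-2-(3,4,5-trimethoxyphenyl)-2,3-dihydrobenzofuran-6(5H)-one F1. The two are diastereomers and are separated by chromatography. Reagent control is given up for separation.

**Step 1 (key step).**
- Risk: slow turnover with the less electrophilic methoxyquinone. The amine catalyst may be used up by displacing the methoxy group of 2. Product hydroquinone and 2 can exchange redox equivalents. Enantiopurity erodes if aldehyde 3 enolises before it closes to the lactol.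
- Fallback: it sets out from 2 and comes back at 8, and replaces the enamine arylation by a formal [3+2] cycloaddition. (E)-1,2,3-Trimethoxy-5-(prop-1-en-1-yl)benzene F2 is made by KOt-Bu isomerisation of commercial elemicin. It is combined with 2 under TiCl4/Ti(OiPr)4 carrying a TADDOL ligand in CH2Cl2 at −78 °C. The titanium chelate of the C1 carbonyl and methoxy oxygen directs the propene β-carbon to quinone C5, and the benzylic cation is captured by the C4 carbonyl oxygen. This known reaction type gives trans-2-aryl-6-methoxy-3-methyl-2,3-dihydrobenzofuran-5-ols, so 8 is reached directly. Enantiopurity then rests on the titanium ligand.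

**Step 3.**
- Risk: loss of C3 integrity through deprotonation of the open aldehyde by the basic reagent, followed by proton exchange. Conversion may stall because the magnesium polyanion separates from solution.
- Fallback: it sets out from 4 and comes back at 8.
  - NaBH4 in MeOH reduces 4 to 2-[(2S)-1-hydroxypropan-2-yl]-5-methoxybenzene-1,4-diol F3, in which C3 can no longer enolise.
  - MOMCl and K2CO3 in acetone protect the two phenols, giving (2S)-2-[4-methoxy-2,5-bis(methoxymethoxy)phenyl]propan-1-ol F4.
  - Buffered Dess–Martin oxidation gives (2S)-2-[4-methoxy-2,5-bis(methoxymethoxy)phenyl]propanal F5.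
  - F5 is treated at −78 °C with 1.2 equiv of 6 to give (2S)-2-[4-methoxy-2,5-bis(methoxymethoxy)phenyl]-1-(3,4,5-trimethoxyphenyl)propan-1-ol F6.
  - HCl in MeOH removes both acetals and closes ring B in the same operation to 8.

**Step 4.**
- Risk: the cation may lose the C3 proton (E1), or take a hydride from C3 to give the tertiary cation stabilised by ring A. Either erases C3 or ends in a stilbene. Incomplete trans selectivity is the lesser risk.
- Fallback: it sets out from 7 and comes back at 8, and replaces the cation by a stereospecific SN2 closure. The carbinol epimers of 7 are separated. The epimer 2-[(1R,2S)-1-hydroxy-1-(3,4,5-trimethoxyphenyl)propan-2-yl]-5-methoxybenzene-1,4-diol F7 is closed under Mitsunobu conditions (PPh3, DIAD, THF, 0 °C). Inversion at C2 gives the trans compound 8. The (1S) epimer is not carried on.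

**Step 5.**
- Risk: loss of the o-quinone during isolation, by tautomerisation at C3 and aromatisation under the acidic iodine by-product. Some oxygen delivery to the other ortho carbon, C4, is a second possibility.
- Fallback: it sets out from 8 and comes back at 9. The IBX oxidation is quenched in the flask with aqueous Na2S2O4, so that the product is isolated and purified as the stable catechol (2S,3S)-3-methyl-2-(3,4,5-trimethoxyphenyl)-2,3-dihydrobenzofuran-5,6-diol F8. Just before step 6, F8 is oxidised with Ag2O and MgSO4 in Et2O under neutral conditions, and the filtered solution of 9 is used directly.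

## Further compounds

F1 | step 6 | (2S,3S,5R)-5-allyl-5-hydroxy-3-methyl-2-(3,4,5-trimethoxyphenyl)-2,3-dihydrobenzofuran-6(5H)-one | C=CC[C@@]1(O)C=C2C(=CC1=O)O[C@H](c1cc(OC)c(OC)c(OC)c1)[C@H]2C
F2 | step 1 | (E)-1,2,3-trimethoxy-5-(prop-1-en-1-yl)benzene | C/C=C/c1cc(OC)c(OC)c(OC)c1
F3 | step 3 | 2-[(2S)-1-hydroxypropan-2-yl]-5-methoxybenzene-1,4-diol | C[C@H](CO)c1cc(O)c(OC)cc1O
F4 | step 3 | (2S)-2-[4-methoxy-2,5-bis(methoxymethoxy)phenyl]propan-1-ol | C[C@H](CO)c1cc(OCOC)c(OC)cc1OCOC
F5 | step 3 | (2S)-2-[4-methoxy-2,5-bis(methoxymethoxy)phenyl]propanal | C[C@H](C=O)c1cc(OCOC)c(OC)cc1OCOC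
F6 | step 3 | (2S)-2-[4-methoxy-2,5-bis(methoxymethoxy)phenyl]-1-(3,4,5-trimethoxyphenyl)propan-1-ol (carbinol epimers) | C[C@H](C(O)c1cc(OC)c(OC)c(OC)c1)c1cc(OCOC)c(OC)cc1OCOC
F7 | step 4 | 2-[(1R,2S)-1-hydroxy-1-(3,4,5-trimethoxyphenyl)propan-2-yl]-5-methoxybenzene-1,4-diol | C[C@H]([C@@H](O)c1cc(OC)c(OC)c(OC)c1)c1cc(O)c(OC)cc1O
F8 | step 5 | (2S,3S)-3-methyl-2-(3,4,5-trimethoxyphenyl)-2,3-dihydrobenzofuran-5,6-diol | C[C@@H]1[C@@H](c2cc(OC)c(OC)c(OC)c2)Oc2cc(O)c(O)cc12
A1 | alternative 1 | (2S,3S,5S)-5-allyl-5-methoxy-3-methyl-4-(triethylsilyloxy)-2-(3,4,5-trimethoxyphenyl)-3,3a,4,5-tetrahydro-2H-benzofuran-6-one (C3a and C4 unassigned) | C=CC[C@]1(OC)C(O[Si](CC)(CC)CC)C2C(=CC1=O)O[C@H](c1cc(OC)c(OC)c(OC)c1)[C@H]2C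
A2 | alternative 1 | (4S,5S)-4-methyl-5-(3,4,5-trimethoxyphenyl)oxolan-2-one carrying at C3 the chain CH(OSiEt3)–C(OMe)(allyl)–COCH3 with (S) at the methoxy carbon | C=CC[C@@](OC)(C(C)=O)C(O[Si](CC)(CC)CC)C1C(=O)O[C@H](c2cc(OC)c(OC)c(OC)c2)[C@H]1C
A3 | alternative 2 | methyl 2-diazo-2-[2-(3,4,5-trimethoxybenzyloxy)-4-(triisopropylsilyloxy)phenyl]acetate | COC(=O)C(=[N+]=[N-])c1ccc(O[Si](C(C)C)(C(C)C)C(C)C)cc1OCc1cc(OC)c(OC)c(OC)c1
A4 | alternative 2 | methyl cis-2-(3,4,5-trimethoxyphenyl)-6-(triisopropylsilyloxy)-2,3-dihydrobenzofuran-3-carboxylate | COC(=O)[C@H]1[C@@H](c2cc(OC)c(OC)c(OC)c2)Oc2cc(O[Si](C(C)C)(C(C)C)C(C)C)ccc12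
A5 | alternative 3 | 4-[(1S,2S)-1-hydroxy-1-(3,4,5-trimethoxyphenyl)propan-2-yl]benzene-1,2-diol | C[C@H]([C@H](O)c1cc(OC)c(OC)c(OC)c1)c1ccc(O)c(O)c1
A6 | alternative 3 | (2S,3S)-3-methyl-2-(3,4,5-trimethoxyphenyl)-2,3-dihydrobenzofuran-5,6-dione | C[C@@H]1[C@@H](c2cc(OC)c(OC)c(OC)c2)OC2=CC(=O)C(=O)C=C12
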